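The plan disconnects the O9–C13 bond of the oxolane (ring C) and the C8–O bond of the tertiary alcohol, both traced back to oxiranes. Ring B carries a trans-diaxial pair of oxygens, 8β on C8 and 9α on C9, and O9 is also bonded to the spiro carbon C13; this is the pattern left by two backside oxirane openings. In one Lewis-acid operation the 8α,9α-oxirane oxygen opens an ethynyl-substituted C13–C16 oxirane and a 7β-tert-butyl carbonate opens the resulting oxonium at C8, closing the oxolane and a 7,8-carbonate and setting C8, C9 and C13. The precursor is a sclareolide-derived 6α-silyloxy-7β-Boc-oxy labdane bis-epoxide.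

Key step: step 16

Remark: the C6 hydroxyl is carried as a triethylsilyl ether, because it must later be removed beside an acetate and an enol ether with buffered fluoride; labdane numbering is used, with C16 as the oxirane methylene and C14/C15 as the ethynyl carbons.

Step 1
Reactants: 1 (+)-sclareolide
Product: 2 methyl 13,14,15,16-tetranorlabd-8-en-12-oate
Conditions: H2SO4 (conc.), MeOH, 65 °C
Reagents that add atoms: methanol, CO
Why: Acid-mediated lactone opening by E1 ionisation of the tertiary C8–O bond with Fischer esterification of the freed acid; reversible protonation should steer the alkene isomers to the tetrasubstituted Δ8 olefin under thermodynamic control, and C5 and C10 are not touched.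

Step 2
Reactants: 2 methyl 13,14,15,16-tetranorlabd-8-en-12-oate
Product: 3 13,14,15,16-tetranorlabd-8-en-12-ol
Conditions: LiAlH4, THF, 0 °C
Reagents that add atoms: none
Why: LiAlH4 reduction of an ester to the primary alcohol; the isolated tetrasubstituted alkene is inert to hydride.

Step 3
Reactants: 3 13,14,15,16-tetranorlabd-8-en-12-ol
Product: 4 12-iodo-13,14,15,16-tetranorlabd-8-ene
Conditions: I2, PPh3, imidazole, CH2Cl2, 0 °C → rt
Reagents that add atoms: iodine, II
Why: Appel-type iodination, an SN2 displacement of the alkoxyphosphonium at an unhindered primary carbon, with imidazole taking up the acid so that the alkene does not migrate.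

Step 4
Reactants: 5 2-bromoprop-2-en-1-ol
Product: 6 (2-bromoallyloxy)(tert-butyl)dimethylsilane
Conditions: TBSCl, imidazole, CH2Cl2, rt
Reagents that add atoms: tert-butyldimethylsilyl chloride, CC(C)(C)[Si](C)(C)Cl
Why: Imidazole-mediated silylation of a primary alcohol, which masks the acidic O–H that would quench the organozinc of step 5.

Step 5
Reactants: 4 12-iodo-13,14,15,16-tetranorlabd-8-ene; 6 (2-bromoallyloxy)(tert-butyl)dimethylsilane
Product: 8 14-(tert-butyldimethylsilyloxy)-15-norlabda-8,13(16)-diene, via alkylzinc iodide 7 (not isolated)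
Conditions: Zn dust, LiCl, THF, 40 °C; then 6, PdCl2(dppf) (5 mol %), THF, 50 °C
Reagents that add atoms: none
Why: Negishi coupling: zinc inserts into the primary C–I bond and the alkylzinc 7 transmetalates to the alkenylpalladium bromide formed from 6, the wide-bite-angle diphosphine favouring reductive elimination over β-hydride loss, so the C12–C13 bond forms without touching the ring alkene.

Step 6
Reactants: 8 14-(tert-butyldimethylsilyloxy)-15-norlabda-8,13(16)-diene
Product: 9 15-norlabda-8,13(16)-dien-14-ol
Conditions: TBAF, THF, 0 °C → rt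
Reagents that add atoms: none
Why: Fluoride-induced cleavage of a primary silyl ether, driven by the strong Si–F bond.

Step 7
Reactants: 9 15-norlabda-8,13(16)-dien-14-ol
Product: 10 (13R)-13,16-epoxy-15-norlabd-8-en-14-ol
Conditions: Ti(OiPr)4 (10 mol %), D-(−)-diisopropyl tartrate (12 mol %), t-BuOOH (decane), 4 Å MS, CH2Cl2, −20 °C
Reagents that add atoms: tert-butyl hydroperoxide, CC(C)(C)OO
Why: Sharpless asymmetric epoxidation: only the allylic alcohol alkene binds to the titanium tartrate, and with the D-(−)-tartrate oxygen is delivered to the face that makes C13 R by reagent control (the distant decalin has no say), while the unfunctionalised ring alkene is left alone.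

Step 8
Reactants: 10 (13R)-13,16-epoxy-15-norlabd-8-en-14-ol
Product: 11 (13S)-13,16-epoxy-15-norlabd-8-en-14-al
Conditions: Dess–Martin periodinane, NaHCO3, CH2Cl2, 0 °C → rt
Reagents that add atoms: none
Why: Dess–Martin oxidation of a primary alcohol to the aldehyde under buffered conditions that spare the oxirane; the α-carbon is quaternary, so C13 cannot epimerise (the descriptor changes only through the priority rules).

Step 9
Reactants: 11 (13S)-13,16-epoxy-15-norlabd-8-en-14-al; 12 dimethyl (1-diazo-2-oxopropyl)phosphonate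
Product: 13 (13R)-13,16-epoxylabd-8-en-14-yne
Conditions: K2CO3, MeOH, 0 °C → rt
Reagents that add atoms: dimethyl (1-diazo-2-oxopropyl)phosphonate (12), COP(=O)(OC)C(=[N+]=[N-])C(C)=O
Why: Ohira–Bestmann alkynylation (Seyferth–Gilbert homologation): methanolysis of 12 gives the diazomethylphosphonate anion, which olefinates the aldehyde, loses N2 and rearranges by a 1,2-hydride shift to the terminal alkyne under conditions too mild to open the oxirane.

Step 10
Reactants: 13 (13R)-13,16-epoxylabd-8-en-14-yne
Product: 14 (13R)-13,16-epoxylabd-8-en-14-yn-7-one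
Conditions: CrO3, 3,5-dimethylpyrazole, CH2Cl2, −20 °C
Reagents that add atoms: chromium trioxide, O=[Cr](=O)=O
Why: Allylic C–H oxidation by the CrO3–3,5-dimethylpyrazole complex, which should convert the ring methylene C7, whose axial 7α-hydrogen is aligned with the alkene π system, into the enone carbonyl in preference to the more hindered side-chain methylene C11 and the C17 methyl, while alkyne and oxirane are not oxidised.

Step 11
Reactants: 14 (13R)-13,16-epoxylabd-8-en-14-yn-7-one
Product: 16 (13R)-13,16-epoxy-6α-hydroxylabd-8-en-14-yn-7-one, via dipotassium enolate acetylide 15 (not isolated)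
Conditions: KN(SiMe3)2 (2.2 equiv), THF, −78 °C; 2-(phenylsulfonyl)-3-phenyloxaziridine, −78 °C; sat. aq. NH4Cl
Reagents that add atoms: 2-(phenylsulfonyl)-3-phenyloxaziridine, O=S(=O)(c1ccccc1)N1OC1c1ccccc1
Why: Davis oxaziridine hydroxylation of the kinetic cross-conjugated C6 enolate (the second equivalent of base parks the alkyne as its acetylide, which is reprotonated on quench); oxygen should enter from the α face because the β face of C6 is blocked by the axial methyl groups on C4 and C10, which sets the equatorial 6α-hydroxyl.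

Step 12
Reactants: 16 (13R)-13,16-epoxy-6α-hydroxylabd-8-en-14-yn-7-one
Product: 17 (13R)-13,16-epoxy-6α-(triethylsilyloxy)labd-8-en-14-yn-7-one
Conditions: TESCl, imidazole, DMF, 0 °C → rt
Reagents that add atoms: chlorotriethylsilane, CC[Si](CC)(CC)Cl
Why: Imidazole-mediated silylation of the secondary α-ketol hydroxyl under conditions too mild for ketol rearrangement.

Step 13
Reactants: 17 (13R)-13,16-epoxy-6α-(triethylsilyloxy)labd-8-en-14-yn-7-one
Product: 18 (13R)-13,16-epoxy-6α-(triethylsilyloxy)labd-8-en-14-yn-7β-ol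
Conditions: NaBH4, CeCl3·7H2O, MeOH, −78 → −20 °C
Reagents that add atoms: none
Why: Luche reduction: CeCl3 enforces 1,2-addition to the enone, and axial delivery of hydride from the α face should give mainly the equatorial 7β-alcohol trans to the 6α-silyloxy group.

Step 14
Reactants: 18 (13R)-13,16-epoxy-6α-(triethylsilyloxy)labd-8-en-14-yn-7β-ol; 19 di-tert-butyl dicarbonate
Product: 20 (13R)-7β-(tert-butoxycarbonyloxy)-13,16-epoxy-6α-(triethylsilyloxy)labd-8-en-14-yne
Conditions: DMAP, Et3N, CH2Cl2, rt
Reagents that add atoms: di-tert-butyl dicarbonate (19), CC(C)(C)OC(=O)OC(=O)OC(C)(C)C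
Why: DMAP-catalysed acylation of the secondary allylic alcohol to its tert-butyl carbonate without a strong base, so the alkyne C–H and the oxirane are untouched.

Step 15
Reactants: 20 (13R)-7β-(tert-butoxycarbonyloxy)-13,16-epoxy-6α-(triethylsilyloxy)labd-8-en-14-yne
Product: 21 (13R)-7β-(tert-butoxycarbonyloxy)-8α,9α:13,16-diepoxy-6α-(triethylsilyloxy)labd-14-yne
Conditions: mCPBA, NaHCO3, CH2Cl2, 0 °C
Reagents that add atoms: 3-chloroperoxybenzoic acid, OOC(=O)c1cccc(Cl)c1
Why: Prilezhaev epoxidation of the electron-rich tetrasubstituted alkene, which should occur on the α face because the β face is screened by the axial C10 methyl and the 7β-carbonate, giving the 8α,9α-oxirane; the terminal alkyne is far less nucleophilic and stays.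

Step 16
Reactants: 21 (13R)-7β-(tert-butoxycarbonyloxy)-8α,9α:13,16-diepoxy-6α-(triethylsilyloxy)labd-14-yne
Product: 23 (13S)-9α,13-epoxy-16-hydroxy-6α-(triethylsilyloxy)labd-14-yne-7β,8β-diyl carbonate, via bridged epoxonium ion 22 (not isolated)
Conditions: BF3·OEt2 (0.5 equiv), CH2Cl2, −40 °C; sat. aq. NaHCO3
Reagents that add atoms: none
Why: BF3 coordinates the less hindered ethynyl oxirane, and the 8α,9α-oxirane oxygen attacks the tertiary propargylic C13 from the rear (5-exo-tet closure of the oxolane), inverting C13 from R to S and giving the bridged epoxonium ion 22. The carbonyl oxygen of the 7β-tert-butyl carbonate then opens 22 at C8 from the β face (5-exo-tet closure of the dioxolanone) and the tert-butyl cation leaves as isobutene, so O9 stays α and O8 ends β, both axial. The closest known reaction type is the Lewis-acid polyepoxide oxacyclisation cascade relayed through epoxonium ions and ended by a tert-butyl carbonate, allied to the familiar opening of epoxy alcohol Boc carbonates to cyclic carbonates. C13 is controlled by the configuration of the Sharpless-derived oxirane through SN2-type inversion (the alkynyl group disfavours a free cation), C8 by the fixed β position of the carbonate, which can only attack anti to the C8–O bond in a trans-diaxial opening, and C9 keeps the α oxygen set by the epoxidation. The step needs attack at the substituted carbons C13 and C8 and five-membered over six-membered closure; the Markovnikov bias of both oxiranes and the geometry of the tethers secure this. The order of the two events does not matter, since prior carbonate attack would free the 9α-hydroxyl, which closes the same oxolane.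

Step 17
Reactants: 23 (13S)-9α,13-epoxy-16-hydroxy-6α-(triethylsilyloxy)labd-14-yne-7β,8β-diyl carbonate
Product: 24 (13S)-9α,13:15,16-diepoxy-6α-(triethylsilyloxy)labd-14-ene-7β,8β-diyl carbonate
Conditions: Mo(CO)6 (30 mol %), Et3N, Et2O, hν (350 nm), rt; then 23, rt
Reagents that add atoms: none
Why: Alkynol cycloisomerisation through a molybdenum vinylidene: (Et3N)Mo(CO)5 isomerises the terminal alkyne to a vinylidene, the C16 hydroxyl adds to its electrophilic α-carbon and protodemetalation releases the 2,3-dihydrofuran (formal 5-endo closure of a but-3-yn-1-ol), a reaction type that tolerates propargylic oxygen substituents; C13 is quaternary and keeps its configuration.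

Step 18
Reactants: 24 (13S)-9α,13:15,16-diepoxy-6α-(triethylsilyloxy)labd-14-ene-7β,8β-diyl carbonate
Product: 25 (13S)-9α,13:15,16-diepoxy-6α-(triethylsilyloxy)labd-14-ene-7β,8β-diol
Conditions: LiAlH4, THF, 0 °C; aq. potassium sodium tartrate
Reagents that add atoms: none
Why: Hydride reduction of the cyclic carbonate to the diol and methanol, chosen over basic methanolysis so that no free alkoxide can shift the neighbouring silyl group; enol ether and silyl ether are inert.

Step 19
Reactants: 25 (13S)-9α,13:15,16-diepoxy-6α-(triethylsilyloxy)labd-14-ene-7β,8β-diol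
Product: 26 (13S)-7β-acetoxy-9α,13:15,16-diepoxy-6α-(triethylsilyloxy)labd-14-en-8β-ol
Conditions: Ac2O, pyridine, DMAP (cat.), CH2Cl2, rt
Reagents that add atoms: acetic anhydride, CC(=O)OC(C)=O
Why: Selective DMAP-catalysed acetylation: the secondary equatorial 7β-hydroxyl is acylated, the tertiary axial 8β-hydroxyl is not.

Step 20
Reactants: 26 (13S)-7β-acetoxy-9α,13:15,16-diepoxy-6α-(triethylsilyloxy)labd-14-en-8β-ol
Product: 27 (13S)-7β-acetoxy-9α,13:15,16-diepoxylabd-14-ene-6α,8β-diol
Conditions: TBAF, AcOH (1:1), THF, 0 °C → rt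
Reagents that add atoms: none
Why: Fluoride desilylation buffered with acetic acid, so that no alkoxide forms that could shift the 7-acetate to O6 and the acid-labile enol ether is not protonated.

Step 21
Reactants: 27 (13S)-7β-acetoxy-9α,13:15,16-diepoxylabd-14-ene-6α,8β-diol
Product: 28 (13S)-7β-acetoxy-9α,13:15,16-diepoxy-8β-hydroxylabd-14-en-6-one
Conditions: Dess–Martin periodinane, NaHCO3, CH2Cl2, 0 °C → rt
Reagents that add atoms: none
Why: Dess–Martin oxidation of the secondary 6α-alcohol to the ketone under neutral buffered conditions; the tertiary hydroxyl cannot be oxidised and C5 and C7 are not exposed to base, so the target should result with all six stereocentres in place.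

Compound list
1 | (+)-sclareolide | C1C[C@H]2C(C)(C)CCC[C@]2(C)[C@H]3CC(=O)O[C@]13C | starting material
2 | methyl 13,14,15,16-tetranorlabd-8-en-12-oate (5α-H, 10β-methyl) | C1C[C@H]2C(C)(C)CCC[C@]2(C)C(CC(=O)OC)=C1C | intermediate
3 | 13,14,15,16-tetranorlabd-8-en-12-ol | C1C[C@H]2C(C)(C)CCC[C@]2(C)C(CCO)=C1C | intermediate
4 | 12-iodo-13,14,15,16-tetranorlabd-8-ene | C1C[C@H]2C(C)(C)CCC[C@]2(C)C(CCI)=C1C | intermediate
5 | 2-bromoprop-2-en-1-ol | OCC(Br)=C | starting material
6 | (2-bromoallyloxy)(tert-butyl)dimethylsilane | C=C(Br)CO[Si](C)(C)C(C)(C)C | intermediate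
7 | (13,14,15,16-tetranorlabd-8-en-12-yl)zinc iodide | C1C[C@H]2C(C)(C)CCC[C@]2(C)C(CC[Zn]I)=C1C | intermediate (not isolated)
8 | 14-(tert-butyldimethylsilyloxy)-15-norlabda-8,13(16)-diene | C1C[C@H]2C(C)(C)CCC[C@]2(C)C(CCC(=C)CO[Si](C)(C)C(C)(C)C)=C1C | intermediate
9 | 15-norlabda-8,13(16)-dien-14-ol | C1C[C@H]2C(C)(C)CCC[C@]2(C)C(CCC(=C)CO)=C1C | intermediate
10 | (13R)-13,16-epoxy-15-norlabd-8-en-14-ol | C1C[C@H]2C(C)(C)CCC[C@]2(C)C(CC[C@]3(CO3)CO)=C1C | intermediate
11 | (13S)-13,16-epoxy-15-norlabd-8-en-14-al | C1C[C@H]2C(C)(C)CCC[C@]2(C)C(CC[C@]3(CO3)C=O)=C1C | intermediate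
12 | dimethyl (1-diazo-2-oxopropyl)phosphonate | COP(=O)(OC)C(=[N+]=[N-])C(C)=O | starting material
13 | (13R)-13,16-epoxylabd-8-en-14-yne | C1C[C@H]2C(C)(C)CCC[C@]2(C)C(CC[C@]3(CO3)C#C)=C1C | intermediate
14 | (13R)-13,16-epoxylabd-8-en-14-yn-7-one | O=C1C[C@H]2C(C)(C)CCC[C@]2(C)C(CC[C@]3(CO3)C#C)=C1C | intermediate
15 | dipotassium C6,C7-dienolate C15-acetylide of 14 | [K+].[K+].[O-]C1=C[C@H]2C(C)(C)CCC[C@]2(C)C(CC[C@]3(CO3)C#[C-])=C1C | intermediate (not isolated)
16 | (13R)-13,16-epoxy-6α-hydroxylabd-8-en-14-yn-7-one | O=C1[C@H](O)[C@H]2C(C)(C)CCC[C@]2(C)C(CC[C@]3(CO3)C#C)=C1C | intermediate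
17 | (13R)-13,16-epoxy-6α-(triethylsilyloxy)labd-8-en-14-yn-7-one | O=C1[C@H](O[Si](CC)(CC)CC)[C@H]2C(C)(C)CCC[C@]2(C)C(CC[C@]3(CO3)C#C)=C1C | intermediate
18 | (13R)-13,16-epoxy-6α-(triethylsilyloxy)labd-8-en-14-yn-7β-ol | O[C@H]1[C@H](O[Si](CC)(CC)CC)[C@H]2C(C)(C)CCC[C@]2(C)C(CC[C@]3(CO3)C#C)=C1C | intermediate
19 | di-tert-butyl dicarbonate | CC(C)(C)OC(=O)OC(=O)OC(C)(C)C | starting material
20 | (13R)-7β-(tert-butoxycarbonyloxy)-13,16-epoxy-6α-(triethylsilyloxy)labd-8-en-14-yne | CC(C)(C)OC(=O)O[C@H]1[C@H](O[Si](CC)(CC)CC)[C@H]2C(C)(C)CCC[C@]2(C)C(CC[C@]3(CO3)C#C)=C1C | intermediate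
21 | (13R)-7β-(tert-butoxycarbonyloxy)-8α,9α:13,16-diepoxy-6α-(triethylsilyloxy)labd-14-yne (key-step precursor) | CC(C)(C)OC(=O)O[C@H]1[C@H](O[Si](CC)(CC)CC)[C@H]2C(C)(C)CCC[C@]2(C)[C@]4(CC[C@]3(CO3)C#C)O[C@]14C | intermediate
22 | bridged epoxonium zwitterion (O9 bonded to C8, C9 and C13; C16–O–BF3; Boc still on O7) | CC(C)(C)OC(=O)O[C@H]1[C@H](O[Si](CC)(CC)CC)[C@H]2C(C)(C)CCC[C@]2(C)[C@@]45CC[C@@](CO[B-](F)(F)F)(C#C)[O+]5[C@]14C | intermediate (not isolated)
23 | (13S)-9α,13-epoxy-16-hydroxy-6α-(triethylsilyloxy)labd-14-yne-7β,8β-diyl carbonate (key-step product) | O=C1O[C@H]2[C@H](O[Si](CC)(CC)CC)[C@H]3C(C)(C)CCC[C@]3(C)[C@@]4(CC[C@@](CO)(C#C)O4)[C@@]2(C)O1 | intermediate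
24 | (13S)-9α,13:15,16-diepoxy-6α-(triethylsilyloxy)labd-14-ene-7β,8β-diyl carbonate | O=C1O[C@H]2[C@H](O[Si](CC)(CC)CC)[C@H]3C(C)(C)CCC[C@]3(C)[C@@]4(CC[C@@]5(C=COC5)O4)[C@@]2(C)O1 | intermediate
25 | (13S)-9α,13:15,16-diepoxy-6α-(triethylsilyloxy)labd-14-ene-7β,8β-diol | O[C@H]1[C@H](O[Si](CC)(CC)CC)[C@H]2C(C)(C)CCC[C@]2(C)[C@@]2(CC[C@@]3(C=COC3)O2)[C@@]1(C)O | intermediate
26 | (13S)-7β-acetoxy-9α,13:15,16-diepoxy-6α-(triethylsilyloxy)labd-14-en-8β-ol | CC(=O)O[C@H]1[C@H](O[Si](CC)(CC)CC)[C@H]2C(C)(C)CCC[C@]2(C)[C@@]2(CC[C@@]3(C=COC3)O2)[C@@]1(C)O | intermediate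
27 | (13S)-7β-acetoxy-9α,13:15,16-diepoxylabd-14-ene-6α,8β-diol | CC(=O)O[C@H]1[C@H](O)[C@H]2C(C)(C)CCC[C@]2(C)[C@@]2(CC[C@@]3(C=COC3)O2)[C@@]1(C)O | intermediate
28 | (13S)-7β-acetoxy-9α,13:15,16-diepoxy-8β-hydroxylabd-14-en-6-one (CNP0284584.1) | CC(=O)O[C@H]1C(=O)[C@H]2C(C)(C)CCC[C@]2(C)[C@@]2(CC[C@@]3(C=COC3)O2)[C@@]1(C)O | target

Total step count: 21. Longest linear sequence: 20 steps (steps 1–3 and 5–21, from 1 to 28); step 4 prepares the coupling partner.

Steps most likely to fail

Step 16 (cascade). The Lewis acid may trigger a 1,2-hydride shift of the activated ethynyl oxirane to an aldehyde, or ionise C13 far enough to erode the inversion, before the weakly nucleophilic oxirane oxygen has attacked. The fallback separates the two ring closures and sets out from 21. A weak Brønsted acid (pyridinium p-toluenesulfonate, CH2Cl2, 0 °C) should open only the more basic tetrasubstituted oxirane with participation of the neighbouring carbonate. This would give (13R)-13,16-epoxy-9α-hydroxy-6α-(triethylsilyloxy)labd-14-yne-7β,8β-diyl carbonate F1, in which the ethynyl oxirane is intact. The free tertiary 9α-hydroxyl of this compound is a better nucleophile than an oxirane oxygen, and the classical acid-catalysed 5-exo cyclisation of an epoxy alcohol (camphorsulfonic acid, CH2Cl2, 0 °C) should then close the oxolane at C13 with inversion and return to the route at 23.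

Step 10 (allylic oxidation). The oxidant may also attack the C11 methylene, carry the oxidation on to a dione, or open the ethynyl oxirane at its Lewis-acidic chromium centre. The fallback sets out from 13 and replaces oxo transfer by an ene and [2,3]-sigmatropic sequence: SeO2 (catalytic) with t-BuOOH in CH2Cl2, which by the usual selectivity rules prefers the ring methylene next to the alkene, should give (13R)-13,16-epoxylabd-8-en-14-yn-7α-ol F2. Oxidation of this allylic alcohol with MnO2 in CH2Cl2 should then give enone 14, where the route is rejoined.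

Step 11 (C6 hydroxylation). Deprotonation may occur at the γ position C11 instead of C6, or the acetylide may consume oxidant. The fallback sets out from 14 and avoids strong base: Mn(OAc)3·2H2O in benzene at reflux acetoxylates enones at the α′ carbon through a trivalent manganese enolate and should give (13R)-6α-acetoxy-13,16-epoxylabd-8-en-14-yn-7-one F3, again from the less hindered α face. Brief methanolysis (K2CO3, MeOH, 0 °C) should then free the hydroxyl and return to the route at 16.

Further compounds
F1 | step 16 | (13R)-13,16-epoxy-9α-hydroxy-6α-(triethylsilyloxy)labd-14-yne-7β,8β-diyl carbonate | O=C1O[C@H]2[C@H](O[Si](CC)(CC)CC)[C@H]3C(C)(C)CCC[C@]3(C)[C@@](O)(CC[C@]4(CO4)C#C)[C@@]2(C)O1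
F2 | step 10 | (13R)-13,16-epoxylabd-8-en-14-yn-7α-ol | O[C@@H]1C[C@H]2C(C)(C)CCC[C@]2(C)C(CC[C@]3(CO3)C#C)=C1C
F3 | step 11 | (13R)-6α-acetoxy-13,16-epoxylabd-8-en-14-yn-7-one | O=C1[C@H](OC(C)=O)[C@H]2C(C)(C)CCC[C@]2(C)C(CC[C@]3(CO3)C#C)=C1C
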